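## Retrosynthetic overview

1. Michaolide A ⇐ 9‑O‑TBS ether ⇐ 14‑membered ring closed last by a SmI2 ketyl‑radical 14‑exo addition of the C14 aldehyde to C1 of a C2‑bound α‑(PhSCH2)‑butenolide, with β‑loss of PhS (forms C1–C14, the trans ring fusion and the exo‑methylene; Ac2O quench).
2. Butenolide ⇐ RCM of a C2 acrylate ester; C2/C3/C4 and the epoxide ⇐ Sharpless epoxidation of a C2 divinyl carbinol (C2 enal + vinylzinc).
3. Acyclic chain ⇐ C9–C10 by Ti(III) radical α‑allylation of enal 5 with allylic bromide 8; C9 resolved by Sharpless kinetic resolution.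
4. 5 ⇐ Brown allylation (sets C5) of acetoxy‑enal 1, then cross‑metathesis with methacrolein; 8 ⇐ Zr‑catalysed carboalumination of butynol ether 6.
5. Ring order: epoxide → butenolide → 14‑membered carbocycle (the α‑methylene‑γ‑lactone appears in the same step).

Assumption: locants are cembrane numbering of the target (lactone O–C2, C1 bears C15(=C17H2)–C16=O; epoxide C3–C4; OAc at C5 and C14; OH at C9; alkenes C7=C8, C11=C12). Target = 1R,2S,3S,4S,5R,9S,14R,7E,11E; these descriptors stay the same in every intermediate. Building blocks 1 (acetate) and 6 (TBS ether) are bought in O‑protected form.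

## Route

**Step 1**
Reactants: 1, (E)‑4‑acetoxy‑2‑methylbut‑2‑enal
Product: 2, (2E,4R)‑4‑hydroxy‑3‑methylhepta‑2,6‑dien‑1‑yl acetate
Conditions: (+)‑Ipc2BOMe, allylMgBr, Et2O (salt‑free); 1, −100 °C; NaBO3·4H2O
Reagents that add atoms: allylmagnesium bromide, C=CC[Mg]Br (as (+)‑Ipc2B‑allyl)
Why: Brown asymmetric allylboration through a chair Zimmerman–Traxler transition state; the (−)‑α‑pinene‑derived reagent attacks the re face of the enal and sets C5 (R).

**Step 2**
Reactants: 2
Product: 3, (2E,4R)‑3‑methylhepta‑2,6‑diene‑1,4‑diyl diacetate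
Conditions: Ac2O, pyridine, DMAP (cat.), CH2Cl2, 0 °C → rt
Reagents that add atoms: acetic anhydride, CC(=O)OC(C)=O
Why: Standard acylation installs the final C5 acetate; no stereocentre is touched.

**Step 3**
Reactants: 3; 4, methacrolein
Product: 5, (2E,4R,6E)‑3,7‑dimethyl‑8‑oxoocta‑2,6‑diene‑1,4‑diyl diacetate
Conditions: 4 (8 equiv), Hoveyda–Grubbs II (5 mol %), CH2Cl2, 40 °C
Reagents that add atoms: none (4 is a reactant)
Why: Olefin cross‑metathesis of a terminal alkene with methacrolein gives the (E)‑2‑methyl enal under thermodynamic control, setting 7E; the trisubstituted C3=C4 alkene is inert.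

**Step 4**
Reactants: 6, tert‑butyl(but‑3‑yn‑1‑yloxy)dimethylsilane
Product: 7, (E)‑5‑(tert‑butyldimethylsilyloxy)‑3‑methylpent‑2‑en‑1‑ol
Conditions: Me3Al, Cp2ZrCl2 (0.25 equiv), CH2Cl2, 0 °C → rt; then n‑BuLi, (CH2O)n, THF, −78 °C → rt
Reagents that add atoms: trimethylaluminium, C[Al](C)C; paraformaldehyde, C=O
Why: Negishi Zr‑catalysed syn‑carboalumination followed by hydroxymethylation of the alanate fixes the 11E trisubstituted alkene.

**Step 5**
Reactants: 7
Product: 8, (E)‑(5‑bromo‑3‑methylpent‑3‑enyloxy)(tert‑butyl)dimethylsilane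
Conditions: CBr4, PPh3, CH2Cl2, −20 °C
Reagents that add atoms: carbon tetrabromide, BrC(Br)(Br)Br
Why: Appel bromination of the primary allylic alcohol proceeds without allylic transposition or loss of alkene geometry.

**Step 6**
Reactants: 5; 8
Product: 9, (2E,4R,6E,8RS,10E)‑13‑(TBSO)‑8‑hydroxy‑3,7,11‑trimethyltrideca‑2,6,10‑triene‑1,4‑diyl diacetate (C9 epimers, about 1:1)
Conditions: Cp2TiCl2 (2.5 equiv), Mn dust, THF, rt; slow addition of 5 and 8 (1.5 equiv); aq. NaH2PO4
Reagents that add atoms: none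
Why: Ti(III) Barbier‑type α‑allylation: the allyl radical from 8 couples at its primary terminus with the Ti‑bound allyloxy radical of the conjugated aldehyde, giving the linear C9–C10 adduct with 11E retained; C9 is not controlled here and is resolved in step 7.

**Step 7**
Reactants: 9
Product: 10, the (9S) epimer of 9 (8S in the trideca numbering)
Conditions: Ti(OiPr)4 (1.0 equiv), D‑(−)‑DIPT (1.2 equiv), t‑BuOOH (0.6 equiv), 4 Å MS, CH2Cl2, −20 °C; recover unreacted alcohol
Reagents that add atoms: none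
Why: Sharpless kinetic resolution: with D‑(−)‑tartrate the (9R) epimer is epoxidised at C7=C8 about 100 times faster, so the (9S) allylic alcohol is recovered (maximum 50 %).

**Step 8**
Reactants: 10
Product: 11, the C9 O‑TBS ether of 10
Conditions: TBSOTf, 2,6‑lutidine, CH2Cl2, −78 °C
Reagents that add atoms: TBSOTf, CC(C)(C)[Si](C)(C)OS(=O)(=O)C(F)(F)F
Why: Silylation of the hindered secondary allylic alcohol; acetates and the primary TBS ether are unaffected.

**Step 9**
Reactants: 11
Product: 12, (2E,4R,6E,8S,10E)‑8,13‑bis(TBSO)‑1‑hydroxy‑3,7,11‑trimethyltrideca‑2,6,10‑trien‑4‑yl acetate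
Conditions: [t‑Bu2Sn(OH)Cl]2 (5 mol %), MeOH/THF, 30 °C
Reagents that add atoms: none
Why: Otera distannoxane‑catalysed transesterification removes the unhindered primary allylic acetate (C2) and leaves the hindered secondary C5 acetate.

**Step 10**
Reactants: 12
Product: 13, (2E,4R,6E,8S,10E)‑8,13‑bis(TBSO)‑3,7,11‑trimethyl‑1‑oxotrideca‑2,6,10‑trien‑4‑yl acetate
Conditions: MnO2, CH2Cl2, rt
Reagents that add atoms: none
Why: Neutral allylic oxidation gives the (E)‑enal at C2 without eliminating the γ‑acetate.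

**Step 11**
Reactants: 13
Product: 14, (3S,4E,6R,8E,10S,12E)‑10,15‑bis(TBSO)‑3‑hydroxy‑5,9,13‑trimethylpentadeca‑1,4,8,12‑tetraen‑6‑yl acetate
Conditions: (CH2=CH)2Zn, (−)‑MIB (10 mol %), toluene, −20 → 0 °C
Reagents that add atoms: divinylzinc, C=C[Zn]C=C
Why: Amino‑alcohol‑catalysed (Noyori/Nugent type) organozinc addition delivers vinyl to the si face of the aldehyde and sets C2 (S); any 2R epimer is mismatched in step 12 and is removed there.

**Step 12**
Reactants: 14
Product: 15, (3S,4S,5S,6R,8E,10S,12E)‑10,15‑bis(TBSO)‑4,5‑epoxy‑3‑hydroxy‑5,9,13‑trimethylpentadeca‑1,8,12‑trien‑6‑yl acetate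
Conditions: Ti(OiPr)4, L‑(+)‑DIPT, t‑BuOOH, 4 Å MS, CH2Cl2, −20 °C
Reagents that add atoms: tert‑butyl hydroperoxide, CC(C)(C)OO
Why: Sharpless asymmetric epoxidation directed by the C2 hydroxyl: the (2S) carbinol is the matched, fast substrate for L‑(+)‑tartrate and gives the erythro epoxide, setting C3 (S) and C4 (S); the monosubstituted vinyl and the remote alkenes do not react.

**Step 13**
Reactants: 15; 16, 2‑(bromomethyl)acrylic acid
Product: 17, the C2 O‑{2‑[(phenylthio)methyl]acryloyl} ester of 15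
Conditions: 16, PhSH, Et3N, CH2Cl2, 0 °C (2‑[(phenylthio)methyl]acrylic acid formed in situ); then 15, EDC·HCl, DMAP, rt
Reagents that add atoms: thiophenol, Sc1ccccc1
Why: Fast thiolate displacement on the bromomethyl acrylate followed by Steglich esterification of the C2 alcohol; the thiol is consumed before 15 is added, so the epoxide is not opened.

**Step 14**
Reactants: 17
Product: 18, (5S)‑3‑[(phenylthio)methyl]furan‑2(5H)‑one bearing the full C3–C14 chain at C5 (C2 of the target)
Conditions: Hoveyda–Grubbs II (10 mol %), toluene (5 mM), 80 °C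
Reagents that add atoms: none
Why: Ring‑closing metathesis between the acrylate methylene and the C1 vinyl group forms the butenolide (C1=C15); the trisubstituted chain alkenes do not take part and C2 is untouched.

**Step 15**
Reactants: 18
Product: 19, the C14 primary alcohol (C9 OTBS retained)
Conditions: HF·pyridine, pyridine, THF, 0 °C
Reagents that add atoms: none
Why: Buffered HF cleaves the unhindered primary TBS ether much faster than the hindered secondary allylic one; epoxide, acetate and butenolide survive.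

**Step 16**
Reactants: 19
Product: 20, the C14 aldehyde (β,γ‑unsaturated; used crude)
Conditions: Dess–Martin periodinane, NaHCO3, CH2Cl2, 0 °C
Reagents that add atoms: none
Why: Buffered Dess–Martin oxidation gives the aldehyde without base‑induced migration of the 11E alkene into conjugation.

**Step 17**
Reactants: 20
Product: 21, 9‑O‑TBS‑michaolide A
Conditions: SmI2 (3 equiv), THF, syringe‑pump addition of 20 over 8 h (final 1 mM), rt; then Ac2O, DMAP, 0 °C
Reagents that add atoms: acetic anhydride, CC(=O)OC(C)=O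
Why: Proposed new method: SmI2 reduces the aldehyde to a ketyl radical that adds 14‑exo‑trig to C1 of the electron‑poor butenolide anti to the C2 substituent (trans C1/C2, so C1 is R); the α‑lactonyl radical then expels PhS• (or is reduced and eliminates PhS−) to give the exo‑methylene, and the Sm(III) alkoxide is acetylated in situ. C14 (R) is predicted from a non‑chelated transition state with the bulky O–Sm(III) anti to C15 and the C14–H over the lactone ring. Closest known chemistry: SmI2 ketyl–olefin additions to butenolides and acrylates, SmI2 Barbier/Reformatsky macrocyclisations, and radical allyl transfer to allyl sulfides by addition–fragmentation.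

**Step 18**
Reactants: 21
Product: 22, michaolide A
Conditions: HF·pyridine, pyridine, THF, 0 °C → rt
Reagents that add atoms: none
Why: Buffered fluoride desilylation frees the C9 allylic alcohol without opening the epoxide, moving an acetate or adding to the α‑methylene lactone.

## Compound list

1 | (E)‑4‑acetoxy‑2‑methylbut‑2‑enal | CC(=O)OC/C=C(\C)C=O | starting material
2 | (2E,4R)‑4‑hydroxy‑3‑methylhepta‑2,6‑dien‑1‑yl acetate | C=CC[C@@H](O)/C(C)=C/COC(C)=O | intermediate
3 | (2E,4R)‑3‑methylhepta‑2,6‑diene‑1,4‑diyl diacetate | C=CC[C@@H](OC(C)=O)/C(C)=C/COC(C)=O | intermediate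
4 | methacrolein | C=C(C)C=O | starting material
5 | (2E,4R,6E)‑3,7‑dimethyl‑8‑oxoocta‑2,6‑diene‑1,4‑diyl diacetate | O=C/C(C)=C/C[C@@H](OC(C)=O)/C(C)=C/COC(C)=O | intermediate
6 | tert‑butyl(but‑3‑yn‑1‑yloxy)dimethylsilane | C#CCCO[Si](C)(C)C(C)(C)C | starting material
7 | (E)‑5‑(tert‑butyldimethylsilyloxy)‑3‑methylpent‑2‑en‑1‑ol | OC/C=C(\C)CCO[Si](C)(C)C(C)(C)C | intermediate
8 | (E)‑(5‑bromo‑3‑methylpent‑3‑enyloxy)(tert‑butyl)dimethylsilane | BrC/C=C(\C)CCO[Si](C)(C)C(C)(C)C | intermediate
9 | C9‑epimeric hydroxy diacetate (5R; 3E,7E,11E; C14 OTBS) | CC(C)(C)[Si](C)(C)OCC/C(C)=C/CC(O)/C(C)=C/C[C@@H](OC(C)=O)/C(C)=C/COC(C)=O | intermediate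
10 | (9S) epimer of 9 | CC(C)(C)[Si](C)(C)OCC/C(C)=C/C[C@H](O)/C(C)=C/C[C@@H](OC(C)=O)/C(C)=C/COC(C)=O | intermediate
11 | C9 O‑TBS ether of 10 | CC(C)(C)[Si](C)(C)OCC/C(C)=C/C[C@H](O[Si](C)(C)C(C)(C)C)/C(C)=C/C[C@@H](OC(C)=O)/C(C)=C/COC(C)=O | intermediate
12 | C2 primary allylic alcohol (C5 OAc, C9/C14 OTBS) | CC(C)(C)[Si](C)(C)OCC/C(C)=C/C[C@H](O[Si](C)(C)C(C)(C)C)/C(C)=C/C[C@@H](OC(C)=O)/C(C)=C/CO | intermediate
13 | C2 (E)‑enal | CC(C)(C)[Si](C)(C)OCC/C(C)=C/C[C@H](O[Si](C)(C)C(C)(C)C)/C(C)=C/C[C@@H](OC(C)=O)/C(C)=C/C=O | intermediate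
14 | (2S) divinyl carbinol | CC(C)(C)[Si](C)(C)OCC/C(C)=C/C[C@H](O[Si](C)(C)C(C)(C)C)/C(C)=C/C[C@@H](OC(C)=O)/C(C)=C/[C@@H](O)C=C | intermediate
15 | (2S,3S,4S,5R,9S) 3,4‑epoxy alcohol | CC(C)(C)[Si](C)(C)OCC/C(C)=C/C[C@H](O[Si](C)(C)C(C)(C)C)/C(C)=C/C[C@@H](OC(C)=O)[C@]1(C)O[C@H]1[C@@H](O)C=C | intermediate
16 | 2‑(bromomethyl)acrylic acid | OC(=O)C(=C)CBr | starting material
17 | C2 2‑[(phenylthio)methyl]acrylate of 15 | CC(C)(C)[Si](C)(C)OCC/C(C)=C/C[C@H](O[Si](C)(C)C(C)(C)C)/C(C)=C/C[C@@H](OC(C)=O)[C@]1(C)O[C@H]1[C@@H](OC(=O)C(=C)CSc1ccccc1)C=C | intermediate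
18 | (2S) α‑(phenylthiomethyl)butenolide, C14 OTBS | CC(C)(C)[Si](C)(C)OCC/C(C)=C/C[C@H](O[Si](C)(C)C(C)(C)C)/C(C)=C/C[C@@H](OC(C)=O)[C@]1(C)O[C@H]1[C@H]1OC(=O)C(CSc2ccccc2)=C1 | intermediate
19 | C14 primary alcohol | OCC/C(C)=C/C[C@H](O[Si](C)(C)C(C)(C)C)/C(C)=C/C[C@@H](OC(C)=O)[C@]1(C)O[C@H]1[C@H]1OC(=O)C(CSc2ccccc2)=C1 | intermediate
20 | C14 aldehyde (cyclisation precursor) | O=CC/C(C)=C/C[C@H](O[Si](C)(C)C(C)(C)C)/C(C)=C/C[C@@H](OC(C)=O)[C@]1(C)O[C@H]1[C@H]1OC(=O)C(CSc2ccccc2)=C1 | intermediate
21 | 9‑O‑TBS‑michaolide A | C=C1C(=O)O[C@H]2[C@H]1[C@H](OC(C)=O)C/C(C)=C/C[C@H](O[Si](C)(C)C(C)(C)C)/C(C)=C/C[C@@H](OC(C)=O)[C@]1(C)O[C@@H]21 | intermediate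
22 | michaolide A | C=C1C(=O)O[C@H]2[C@H]1[C@H](OC(C)=O)C/C(C)=C/C[C@H](O)/C(C)=C/C[C@@H](OC(C)=O)[C@]1(C)O[C@@H]21 | target

## Step count and risks

Total steps: 18. Longest linear sequence: 16 (steps 1–3 and 6–18); side branch of 2 steps (4–5).

Steps most likely to fail:

1. **Step 17 (SmI2 radical macrocyclisation).** Risks are simple reduction or pinacol coupling of the aldehyde, the wrong C14 epimer, and translactonisation by the C14 alkoxide. Fallback: leave out PhSH in step 13 so the allylic bromide is kept, and close the ring by an intramolecular CrCl2‑ or In‑mediated Barbier allylation of the aldehyde (organometallic, closed transition state relating C1 and C14), then acetylate. If only the 14‑epi alcohol is obtained, quench with water instead of Ac2O and install the acetate with inversion by Mitsunobu reaction (AcOH, DIAD, PPh3), at no extra step.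
2. **Steps 6–7 (Ti(III) α‑allylation and resolution).** Risks are γ‑adduct or pinacol by‑products, and loss of half the material because C9 is uncontrolled. Fallback: oxidise the C9 epimer mixture to the C7‑ene‑9‑one with MnO2 and set C9 by reagent‑controlled CBS reduction, replacing the resolution with a stereoselective reduction.
3. **Step 9 (primary versus secondary acetate).** Risk is partial loss of the C5 acetate. Fallback: change the protecting‑group plan so that no acetate differentiation is needed: carry C2 as a silyl ether from the start (TBS ether of (E)‑4‑hydroxy‑2‑methylbut‑2‑enal in place of 1, with C14 as TBDPS) and unveil C2–OH by mild acid before step 10.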